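The three oxygens of ring A sit on alternate carbons (C5, C7, C8a). A 1,3-dioxygenated butadiene supplying C5–C8 leaves exactly this pattern once it is fused onto the C4a=C8a alkene of ring C. Everything therefore rests on cutting C4a–C5 and C8–C8a. In one operation a vinylketene silyl acetal adds (4+2) to that alkene, the C4a nucleofuge and methanol depart, and ring A is built and aromatised. The precursor is an (S)-2-aryl-2,3-dihydropyran-4-one that already holds C2. On its C5 (future C4a) it carries a phenylsulfinyl group, preferred to a halide because it activates the alkene and leaves by syn elimination with the cis hydrogen at C8a.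

Key step: step 5

Remarks
- Configuration: in the target string the order O1, H, aryl, C3 with @ corresponds to 2S (O1 > aryl > C3 > H).
- Assumption (step 1): the BINOL–titanium catalyst is taken to show the same facial sense as in allylations and Mukaiyama aldol additions of aromatic aldehydes, that is (S)-ligand, Si face, (S)-carbinol carbon. If a first run shows the opposite sense, (R)-BINOL is used and nothing else changes.
- Structure: the commercial E isomer of methyl 3-methoxybut-2-enoate has the methoxy group trans and the methyl group cis to the ester, COC(=O)/C=C(\C)OC. The string COC(=O)/C=C(/C)OC would be the Z isomer.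
- Numbering: ring atoms are given in flavanone numbering. C5 and C6 of the pyranone become C4a and C8a.
- Step 5: if the C5 acetal expels silanol instead of methanol, the target forms directly, so both modes of aromatisation converge after step 6.

Step 1
Reactants: 1 3,4,5-trimethoxybenzaldehyde; 2 (E)-1-methoxy-3-(trimethylsilyloxy)buta-1,3-diene
Product: 4 (S)-2-(3,4,5-trimethoxyphenyl)-2,3-dihydro-4H-pyran-4-one, via open-chain aldol silyl ether 3 (not isolated)
Conditions: (S)-BINOL (20 mol %), Ti(OiPr)4 (10 mol %), 4 Å MS, Et2O, −20 °C; then CF3CO2H, CH2Cl2, 0 °C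
Reagents that add atoms: none
Why: The (S)-BINOL–titanium Lewis acid binds the aldehyde and exposes its Si face to the silyl dienol ether, so that a Mukaiyama aldol addition (the stepwise form of the catalytic enantioselective hetero-Diels–Alder reaction) sets C2 as S in 3, and CF3CO2H then closes the ring by oxa-Michael addition and loss of methanol.

Step 2
Reactants: 4 (S)-2-(3,4,5-trimethoxyphenyl)-2,3-dihydro-4H-pyran-4-one
Product: 6 (S)-5-(phenylsulfanyl)-2-(3,4,5-trimethoxyphenyl)-2,3-dihydro-4H-pyran-4-one, via chloro sulfide adduct 5 (not isolated)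
Conditions: PhSSPh (0.5 equiv), SO2Cl2 (0.5 equiv), CH2Cl2, 0 °C; added to 4, CH2Cl2, −78 → 0 °C; then Et3N, 0 °C
Reagents that add atoms: benzenesulfenyl chloride, ClSc1ccccc1 (made in the flask from diphenyl disulfide, c1ccc(SSc2ccccc2)cc1)
Why: Electrophilic sulfenylation of an enol ether by addition–elimination: PhSCl attacks C5, the nucleophilic α-carbon of the vinylogous ester, chloride caps the C6 oxocarbenium ion to give 5, and Et3N removes the now acidic C5 hydrogen and expels chloride (E1cB), all at temperatures at which the trimethoxyphenyl ring and C2 should stay untouched.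

Step 3
Reactants: 6 (S)-5-(phenylsulfanyl)-2-(3,4,5-trimethoxyphenyl)-2,3-dihydro-4H-pyran-4-one
Product: 7 (2S)-5-(phenylsulfinyl)-2-(3,4,5-trimethoxyphenyl)-2,3-dihydro-4H-pyran-4-one (both epimers at sulfur)
Conditions: mCPBA (1.0 equiv), CH2Cl2, −78 → −20 °C
Reagents that add atoms: mCPBA (3-chloroperoxybenzoic acid), O=C(OO)c1cccc(Cl)c1
Why: Chemoselective sulfide-to-sulfoxide oxidation with one equivalent of peracid is far faster than epoxidation of the electron-poor alkene or further oxidation to the sulfone; the new stereocentre at sulfur is not controlled (both epimers are carried on) because it is lost in step 5.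

Step 4
Reactants: 8 methyl (E)-3-methoxybut-2-enoate
Product: 10 1,3-dimethoxy-1-(trimethylsilyloxy)buta-1,3-diene, via lithium dienolate 9 (not isolated)
Conditions: LiN(iPr)2 (LDA, commercial solution), THF, −78 °C; then Me3SiCl, −78 → 0 °C; distillation
Reagents that add atoms: chlorotrimethylsilane, C[Si](C)(C)Cl
Why: Kinetic γ-deprotonation of the methyl group, which lies cis to the ester in the E isomer and is within reach of the ester-bound amide base, gives the extended dienolate 9, and the oxophilic silyl chloride traps it on oxygen (O-silylation of an ester dienolate to a vinylketene silyl acetal); the geometry of the new C1=C2 bond is irrelevant because that carbon becomes aromatic C5.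

Step 5
Reactants: 7 (2S)-5-(phenylsulfinyl)-2-(3,4,5-trimethoxyphenyl)-2,3-dihydro-4H-pyran-4-one; 10 1,3-dimethoxy-1-(trimethylsilyloxy)buta-1,3-diene
Product: 14 (2S)-5-hydroxy-7-methoxy-2-(3,4,5-trimethoxyphenyl)chroman-4-one, via cis-fused cycloadduct 11 (not isolated), via dihydroarene acetal 12 (not isolated), via aryl silyl ether 13 (not isolated)
Conditions: 10 (3 equiv), toluene, 90 °C, sealed tube; then 0.5 M HCl, THF, 0 °C
Reagents that add atoms: none
Why: Proposed new method: the CH2 terminus of 10, which carries the largest HOMO coefficient, bonds to C6 of 7 (future C8a), the β-carbon of an alkene whose C5 holds two acceptors (ketone, sulfinyl), and the acetal carbon closes on C5 (future C4a), so that ring A forms as a six-membered carbocycle by an asynchronous, suprafacial, normal-demand (4+2) cycloaddition giving 11. Suprafacial addition leaves the sulfinyl group on C4a and the hydrogen on C8a cis, the geometry that the five-centre thermal syn elimination of a β-keto sulfoxide requires, so benzenesulfenic acid should depart at the reaction temperature and 12 should regain the C4a=C8a alkene before the C8a–O1 bond can ionise, whereas a halide at C4a would find neither an anti nor an acidic hydrogen. Ionisation of the doubly allylic C5 acetal and loss of a C8 proton (1,4-elimination of methanol) then give arene 13, and dilute acid frees the hydrogen-bonded phenol 14. The closest known reaction types are the Diels–Alder aromatisation of vinylketene acetals on haloquinones and the Diels–Alder/sulfoxide elimination sequence of sulfinylquinones and 3-sulfinylchromones, but a monocyclic 2,3-dihydropyran-4-one has not served as the two-carbon partner. The sp3 centres created at C4a, C5 and C8a are uncontrolled and all vanish, so neither facial nor endo/exo selectivity matters; the one selectivity needed is regiochemical, and the matched polarisation of the 1,3-dioxygenated diene and the push–pull alkene secures it. C2 stays outside the reacting π system and the medium is neutral, so no retro-oxa-Michael opening should erode its configuration.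

Step 6
Reactants: 14 (2S)-5-hydroxy-7-methoxy-2-(3,4,5-trimethoxyphenyl)chroman-4-one
Product: 15 (2S)-5,7-dimethoxy-2-(3,4,5-trimethoxyphenyl)chroman-4-one (target)
Conditions: MeOH, PPh3, DIAD, THF, 0 °C → rt
Reagents that add atoms: methanol, CO
Why: Mitsunobu etherification: the ortho-acyl phenol is acidic enough to protonate the PPh3–DIAD betaine, and its phenoxide is methylated by the methoxyphosphonium ion in an SN2 step under essentially neutral conditions, so the C3 enolate that would open ring C by retro-oxa-Michael reaction is not formed and C2 keeps its configuration.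

Compound list
1 | 3,4,5-trimethoxybenzaldehyde | COc1cc(C=O)cc(OC)c1OC | starting material
2 | (E)-1-methoxy-3-(trimethylsilyloxy)buta-1,3-diene | CO/C=C/C(=C)O[Si](C)(C)C | starting material
3 | (5S,1E)-1-methoxy-5-(3,4,5-trimethoxyphenyl)-5-(trimethylsilyloxy)pent-1-en-3-one | CO/C=C/C(=O)C[C@H](O[Si](C)(C)C)c1cc(OC)c(OC)c(OC)c1 | intermediate
4 | (S)-2-(3,4,5-trimethoxyphenyl)-2,3-dihydro-4H-pyran-4-one | O=C1C=CO[C@H](c2cc(OC)c(OC)c(OC)c2)C1 | intermediate
5 | (2S)-6-chloro-5-(phenylsulfanyl)-2-(3,4,5-trimethoxyphenyl)tetrahydro-4H-pyran-4-one (C5/C6 not defined) | O=C1C(Sc2ccccc2)C(Cl)O[C@H](c2cc(OC)c(OC)c(OC)c2)C1 | intermediate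
6 | (S)-5-(phenylsulfanyl)-2-(3,4,5-trimethoxyphenyl)-2,3-dihydro-4H-pyran-4-one | O=C1C(Sc2ccccc2)=CO[C@H](c2cc(OC)c(OC)c(OC)c2)C1 | intermediate
7 | (2S)-5-(phenylsulfinyl)-2-(3,4,5-trimethoxyphenyl)-2,3-dihydro-4H-pyran-4-one (both epimers at sulfur) | O=C1C(S(=O)c2ccccc2)=CO[C@H](c2cc(OC)c(OC)c(OC)c2)C1 | intermediate
8 | methyl (E)-3-methoxybut-2-enoate | COC(=O)/C=C(\C)OC | starting material
9 | lithium 1,3-dimethoxybuta-1,3-dien-1-olate | C=C(OC)C=C(OC)[O-].[Li+] | intermediate
10 | 1,3-dimethoxy-1-(trimethylsilyloxy)buta-1,3-diene | C=C(OC)C=C(OC)O[Si](C)(C)C | intermediate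
11 | (2S)-5,7-dimethoxy-4a-(phenylsulfinyl)-2-(3,4,5-trimethoxyphenyl)-5-(trimethylsilyloxy)-2,3,4a,5,8,8a-hexahydro-4H-chromen-4-one (cis ring fusion; C4a, C5, C8a and sulfur not defined) | COC1=CC(OC)(O[Si](C)(C)C)C2(S(=O)c3ccccc3)C(C1)O[C@H](c1cc(OC)c(OC)c(OC)c1)CC2=O | intermediate
12 | (2S)-5,7-dimethoxy-2-(3,4,5-trimethoxyphenyl)-5-(trimethylsilyloxy)-2,3,5,8-tetrahydro-4H-chromen-4-one (C5 not defined) | COC1=CC(OC)(O[Si](C)(C)C)C2=C(C1)O[C@H](c1cc(OC)c(OC)c(OC)c1)CC2=O | intermediate
13 | (2S)-7-methoxy-2-(3,4,5-trimethoxyphenyl)-5-(trimethylsilyloxy)chroman-4-one | COc1cc(O[Si](C)(C)C)c2c(c1)O[C@H](c1cc(OC)c(OC)c(OC)c1)CC2=O | intermediate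
14 | (2S)-5-hydroxy-7-methoxy-2-(3,4,5-trimethoxyphenyl)chroman-4-one, i.e. (2S)-5-hydroxy-7,3',4',5'-tetramethoxyflavanone | COc1cc(O)c2c(c1)O[C@H](c1cc(OC)c(OC)c(OC)c1)CC2=O | intermediate
15 | (2S)-5,7-dimethoxy-2-(3,4,5-trimethoxyphenyl)chroman-4-one, i.e. (2S)-5,7,3',4',5'-pentamethoxyflavanone | COc1cc(OC)c2c(c1)O[C@H](c1cc(OC)c(OC)c(OC)c1)CC2=O | target

Total step count: 6
Longest linear sequence: 5 steps (1 → 4 → 6 → 7 → 14 → 15); step 4 is a one-step branch.

Steps most likely to fail

**Step 5 (the step beyond known chemistry).**
- Risk: the push–pull alkene may react too slowly. The diene could then be lost to silyl transfer onto the sulfinyl oxygen (Pummerer-type diversion). Alternatively, conjugate addition could be followed by expulsion of the ring oxygen instead of ring closure.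
- Fallback: this uses known chemistry and buys ring A instead of building it. It sets out from 1 and comes back at 15. Claisen–Schmidt condensation of 1 with commercial 2'-hydroxy-4',6'-dimethoxyacetophenone (KOH, EtOH, rt) should give the chalcone (E)-1-(2-hydroxy-4,6-dimethoxyphenyl)-3-(3,4,5-trimethoxyphenyl)prop-2-en-1-one F1. Intramolecular oxa-Michael addition (NaOAc, EtOH, reflux) closes ring C to racemic 5,7-dimethoxy-2-(3,4,5-trimethoxyphenyl)chroman-4-one F2. Kinetic resolution by asymmetric transfer hydrogenation follows (RuCl(p-cymene)[(R,R)-TsDPEN], HCO2H/Et3N, EtOAc, rt). This catalyst delivers (4R) benzylic alcohols and adds hydride anti to the aryl group, so it should reduce the matched (2R) ketone to the 2,4-cis alcohol (2R,4R)-5,7-dimethoxy-2-(3,4,5-trimethoxyphenyl)chroman-4-ol F3. The (2S) ketone 15 is left behind and is separated by chromatography.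

**Step 6.**
- Risk: the hydrogen bond to C4=O may keep the phenol from reacting. Forcing the alkylation may open ring C by retro-oxa-Michael reaction, with loss of enantiopurity.
- Fallback: the carbonyl is removed for the duration of the alkylation. It sets out from 14 and comes back at 15. Luche reduction (NaBH4, CeCl3·7H2O, MeOH, −20 °C), with hydride adding anti to the equatorial aryl group, should give the 2,4-cis diol (2S,4S)-7-methoxy-2-(3,4,5-trimethoxyphenyl)chromane-4,5-diol F4. Without the ketone there is neither chelation nor an enolate route to ring opening. An ordinary Williamson methylation of the phenol (MeI, K2CO3, acetone, rt) should therefore give (2S,4S)-5,7-dimethoxy-2-(3,4,5-trimethoxyphenyl)chroman-4-ol F5. Oxidation of this electron-rich benzylic alcohol (MnO2, CH2Cl2, rt) returns 15 and erases the temporary C4 centre.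

**Step 2.**
- Risk: the sulfenyl chloride may attack the trimethoxyphenyl ring, or attack at C5 may be sluggish.
- Fallback: the electrophilic C–S bond formation is replaced by cross-coupling. It sets out from 4 and comes back at 6. α-Iodination of the enone under nucleophilic catalysis (I2, pyridine, CH2Cl2, rt) runs through conjugate addition of pyridine, iodination of the enolate and elimination. An arene cannot enter this pathway. It should give (S)-5-iodo-2-(3,4,5-trimethoxyphenyl)-2,3-dihydro-4H-pyran-4-one F6. A base-free palladium-catalysed C–S coupling (Bu3SnSPh, Pd(PPh3)4, toluene, 80 °C) then gives 6.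

Further compounds
F1 | step 5 | (E)-1-(2-hydroxy-4,6-dimethoxyphenyl)-3-(3,4,5-trimethoxyphenyl)prop-2-en-1-one | COc1cc(O)c(C(=O)/C=C/c2cc(OC)c(OC)c(OC)c2)c(OC)c1
F2 | step 5 | racemic 5,7-dimethoxy-2-(3,4,5-trimethoxyphenyl)chroman-4-one | COc1cc(OC)c2c(c1)OC(c1cc(OC)c(OC)c(OC)c1)CC2=O
F3 | step 5 | (2R,4R)-5,7-dimethoxy-2-(3,4,5-trimethoxyphenyl)chroman-4-ol | COc1cc(OC)c2c(c1)O[C@@H](c1cc(OC)c(OC)c(OC)c1)C[C@H]2O
F4 | step 6 | (2S,4S)-7-methoxy-2-(3,4,5-trimethoxyphenyl)chromane-4,5-diol | COc1cc(O)c2c(c1)O[C@H](c1cc(OC)c(OC)c(OC)c1)C[C@@H]2O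
F5 | step 6 | (2S,4S)-5,7-dimethoxy-2-(3,4,5-trimethoxyphenyl)chroman-4-ol | COc1cc(OC)c2c(c1)O[C@H](c1cc(OC)c(OC)c(OC)c1)C[C@@H]2O
F6 | step 2 | (S)-5-iodo-2-(3,4,5-trimethoxyphenyl)-2,3-dihydro-4H-pyran-4-one | O=C1C(I)=CO[C@H](c2cc(OC)c(OC)c(OC)c2)C1
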